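(All runs stem from a simulated flask from invented constants; noise was put on by code.)

A small charge of starting material, 5.3 mM in the green run, stood after 8.00 min at 44% target with 8% starting material left. That reads as 2.33 mM of target. The blue run, with 25 mM, averages 3.38 mM over its last two readings, and this figure is the end stock of target, meaning the percentage late in a run times the charge. The charge rose 4.72-fold, more than the stock, which rose 1.45-fold.

| setting | green | blue | west | south-east | south-west | east |
|---|---|---|---|---|---|---|
| starting material | 5.3 mM | 25 mM | 6.0 mM | 40 mM | 15 mM | 10 mM |
| remark | run made earlier | run made earlier |  |  |  |  |
| time |  |  | 10 min | 10 min | 10 min | 10 min |

- green (time / min: target / %, starting material / %): 0.667: 14, 81; 2.00: 22, 52; 3.00: 25, 35; 5.00: 35, 19; 8.00: 44, 8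
- blue (time / min: target / %, starting material / %): 0.500: 7, 67; 1.00: 10, 45; 2.00: 7, 31; 4.00: 15, 12; 8.00: 12, 0

(each reading ± 2 percentage points)

- the flasks by amount of target, in percent of the starting material charged, highest first, at 10 min (west / south-east / south-west / east)
- the amount of target, in percent of the starting material charged of the flask you put first, at 10 min
- the amount of target, in percent of the starting material charged of the flask you put last, at 10 min

- in percentages every species weighs as the starting material in it: one homo dimer or side product counts as two
- steps under discussion: starting material <-> other conformer; starting material -> target; other conformer -> isomer of the product; 2 starting material -> homo dimer; starting material + target -> side product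
- in a conversion other conformer counts as not yet reacted

Two chemists compare rates at one moment. If starting material -> target and starting material + target -> side product run as written, both rates carry starting material as a factor, so it cancels from the ratio of target made to target used, and that ratio falls as target builds up and drifts down to one at a ceiling, a steady state for target.

The first chemist takes the blue stock as that ceiling and simply divides it by the charge: 56.2% for west and 8.44% for south-east.

The second chemist objects that a small charge may run down before it nears the ceiling, and points to the green stock, which stood lower than the blue one with 8% starting material read as left. So each flask should borrow the stock of its nearest run, which gives west 38.9% and leaves south-east unchanged.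

The forecast, “Dilution favours target”, stands on the second side but with its own figures, west > east > south-west > south-east, 40% and 10%.

The simulation gives west > east > south-west > south-east, with west at 38.1% and south-east at 9.82%.

    starting material ⇌ other conformer (K = 0.0117, k = 2.02 min⁻¹)
    starting material → target (k = 0.189 min⁻¹)
    other conformer → isomer of the product (k = 0.472 min⁻¹)
    2 starting material → homo dimer (k = 14.5 M⁻¹ min⁻¹)
    starting material + target → side product (k = 42.9 M⁻¹ min⁻¹)

West therefore holds 2.29 mM of target and south-east 3.93 mM, so the stock of west is smaller and the first chemist's 56.2% fails there. At the strong end the same division came within 1.4 percentage points of south-east. The neighbouring flask, south-east with 160 mM of starting material, is reckoned the same way: the blue stock divided by that charge gives 2.11%. The simulation gives 2.70% at 10.0 min, which is 4.32 mM of target, beside 16.0% side product, and the ceiling, the constant of starting material -> target over that of starting material + target -> side product, stands at 4.41 mM.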